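**Retrosynthetic overview**
1. Target 27 ⇐ global acid deprotection of (2S)-flavanone 26 ⇐ catalyst-controlled oxa-Michael closure of 2'-hydroxychalcone 25 ⇐ Claisen–Schmidt of acetophenone 20 with aldehyde 24.
2. 20 ⇐ ortho-acetylation of phenol 18. Its single free OH (future O1, put on resorcinol by C–H borylation and a B→O 1,2-shift) directs both ortho C–C bonds and fixes the 8-regiochemistry.
3. Key C1''–C2'' disconnection: 18 ⇐ salicylaldehyde 5 + secondary boronic acid 14, by a diazo-triggered 1,2-shift of the alkyl group from boron to carbon (retention), then protodeboronation.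
4. 14 ⇐ sparteine-controlled lithiation–borylation (1,2-metallate shift) of benzoate 8 with prenyl boronate 10; (S)-3-bromo-2-methylpropan-1-ol supplies C3''.
5. Ring order: A and B rings enter intact as resorcinol; the pyranone C ring is the only ring built and is closed last.

Assumption: the target is taken as drawn, (2S) at the flavanone carbon and (2R,3R) in the side chain (C1''–C4'' counted from the ring); enantiopure (S)-3-bromo-2-methylpropan-1-ol and (−)-sparteine are taken as commercially available.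

**Route**

Step 1
Reactants: 1 resorcinol
Product: 2 1,3-bis(methoxymethoxy)benzene
Conditions: MOMCl (2.5 equiv), iPr2NEt (3 equiv), CH2Cl2, 0 °C to rt
Reagents that add atoms: chloromethyl methyl ether, COCCl
Why: Williamson-type O-alkylation (MOM protection) of both phenols; no stereocentre.

Step 2
Reactants: 2 1,3-bis(methoxymethoxy)benzene
Product: 4 3,5-bis(methoxymethoxy)phenol, via aryl pinacol boronate 3 (not isolated)
Conditions: [Ir(OMe)(cod)]2 (1.5 mol %), dtbpy (3 mol %), B2pin2 (1.0 equiv), THF, 80 °C; then 30% H2O2, 2 M NaOH, 0 °C to rt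
Reagents that add atoms: hydrogen peroxide, OO; bis(pinacolato)diboron, CC1(C)OB(OC1(C)C)B1OC(C)(C)C(C)(C)O1 (Bpin of 3 only)
Why: Sterically governed Ir-catalysed C–H borylation takes the only C–H flanked by two hydrogens, and peroxide oxidation turns C–B into C–O by a 1,2-aryl shift from boron to oxygen, giving the one free phenol that becomes O1.

Step 3
Reactants: 4 3,5-bis(methoxymethoxy)phenol
Product: 5 2-hydroxy-4,6-bis(methoxymethoxy)benzaldehyde
Conditions: MgCl2 (2 equiv), Et3N (4 equiv), (CH2O)n (6 equiv), MeCN, reflux; cold 1 M HCl work-up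
Reagents that add atoms: paraformaldehyde (formaldehyde), C=O
Why: Magnesium-mediated ortho-formylation (Casiraghi–Skattebøl): the Mg phenoxide delivers formaldehyde to the ortho carbon and a second formaldehyde oxidises the benzylic alkoxide by hydride transfer; the two ortho sites are equivalent.

Step 4
Reactants: 6 (S)-3-bromo-2-methylpropan-1-ol
Product: 7 (S)-(3-bromo-2-methylpropoxy)(tert-butyl)dimethylsilane
Conditions: TBSCl (1.1 equiv), imidazole (2 equiv), CH2Cl2, 0 °C to rt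
Reagents that add atoms: tert-butyldimethylsilyl chloride, CC(C)(C)[Si](C)(C)Cl
Why: Standard silyl ether protection; the stereocentre is not involved.

Step 5
Reactants: 7 (S)-(3-bromo-2-methylpropoxy)(tert-butyl)dimethylsilane
Product: 8 (R)-3-[(tert-butyldimethylsilyl)oxy]-2-methylpropyl 2,4,6-triisopropylbenzoate
Conditions: 2,4,6-triisopropylbenzoic acid (1.2 equiv), Cs2CO3 (1.5 equiv), Bu4NI (cat.), DMF, 70 °C
Reagents that add atoms: 2,4,6-triisopropylbenzoic acid, CC(C)c1cc(C(C)C)c(C(=O)O)c(C(C)C)c1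
Why: SN2 alkylation of the hindered carboxylate at the primary bromide; the adjacent stereocentre is untouched (the descriptor changes only through CIP priorities).

Step 6
Reactants: 9 1-chloro-3-methylbut-2-ene
Product: 10 4,4,5,5-tetramethyl-2-(3-methylbut-2-en-1-yl)-1,3,2-dioxaborolane
Conditions: B2pin2 (1.1 equiv), Pd2(dba)3 (0.5 mol %), THF, 60 °C
Reagents that add atoms: bis(pinacolato)diboron, CC1(C)OB(OC1(C)C)B1OC(C)(C)C(C)(C)O1
Why: Pd-catalysed Miyaura-type allylic borylation through a π-allyl complex gives the linear prenyl boronate.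

Step 7
Reactants: 8 (R)-3-[(tert-butyldimethylsilyl)oxy]-2-methylpropyl 2,4,6-triisopropylbenzoate; 10 4,4,5,5-tetramethyl-2-(3-methylbut-2-en-1-yl)-1,3,2-dioxaborolane
Product: 13 tert-butyl{[(2R,3S)-2,6-dimethyl-3-(4,4,5,5-tetramethyl-1,3,2-dioxaborolan-2-yl)hept-5-en-1-yl]oxy}dimethylsilane, via α-lithiated benzoate 11 (not isolated), via lithium boronate complex 12 (not isolated)
Conditions: s-BuLi (1.2 equiv), (−)-sparteine (1.2 equiv), Et2O, −78 °C, 5 h; 10 (1.5 equiv), −78 °C, 1 h; then rt to 35 °C, 16 h; aq NH4Cl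
Reagents that add atoms: sec-butyllithium, CCC(C)[Li] (Li of 11 and 12 only)
Why: Hoppe sparteine-mediated deprotonation then Aggarwal lithiation–borylation: (−)-sparteine removes the pro-S proton, boron captures the carbanion with retention, and the prenyl group makes a stereospecific 1,2-metallate shift from boron to carbon anti to the benzoate (inversion), which sets C3 of 13 as S under reagent control.

Step 8
Reactants: 13 tert-butyl{[(2R,3S)-2,6-dimethyl-3-(4,4,5,5-tetramethyl-1,3,2-dioxaborolan-2-yl)hept-5-en-1-yl]oxy}dimethylsilane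
Product: 14 [(2R,3S)-1-[(tert-butyldimethylsilyl)oxy]-2,6-dimethylhept-5-en-3-yl]boronic acid
Conditions: NaIO4 (3 equiv), NH4OAc (3 equiv), acetone/H2O 2:1, rt
Reagents that add atoms: water, O
Why: Periodate glycol cleavage of the released pinacol drives ester hydrolysis to the free boronic acid; the C–B stereocentre, alkene and silyl ether are untouched.

Step 9
Reactants: 5 2-hydroxy-4,6-bis(methoxymethoxy)benzaldehyde; 14 [(2R,3S)-1-[(tert-butyldimethylsilyl)oxy]-2,6-dimethylhept-5-en-3-yl]boronic acid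
Product: 18 2-[(2R,3R)-4-[(tert-butyldimethylsilyl)oxy]-3-methyl-2-(3-methylbut-2-en-1-yl)butyl]-3,5-bis(methoxymethoxy)phenol, via N-tosylhydrazone 15 (not isolated), via aryldiazomethane 16 (not isolated), via benzylic boronic acid 17 (not isolated)
Conditions: 5 (1.5 equiv), TsNHNH2 (1.5 equiv), 1,4-dioxane, 60 °C, 1 h; then 14 (1.0 equiv), K2CO3 (4 equiv), H2O (2 equiv), 110 °C, 3 h, Ar
Reagents that add atoms: 4-methylbenzenesulfonohydrazide, Cc1ccc(cc1)S(=O)(=O)NN (N and Ts of 15 and 16 only)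
Why: Proposed new method: an enantiospecific deoxygenative sp3–sp3 coupling in which diazoalkane 16 (Bamford–Stevens from 15) attacks the empty boron orbital of secondary boronic acid 14 (pre-associated through the ortho-phenoxide), the boronate loses N2 with a 1,2-shift of the C2'' alkyl group from boron to carbon (retention at the migrating stereocentre, as in every 1,2-metallate shift), and the benzylic C–B bond of 17 is protodeboronated in situ; the closest known reactions are the metal-free reductive coupling of tosylhydrazones with achiral boronic acids (Barluenga type) and the Hooz/Brown homologation of chiral organoboranes with diazo compounds, neither shown for an enantioenriched α-branched acyclic secondary boronic acid on a salicylaldehyde hydrazone.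

Step 10
Reactants: 18 2-[(2R,3R)-4-[(tert-butyldimethylsilyl)oxy]-3-methyl-2-(3-methylbut-2-en-1-yl)butyl]-3,5-bis(methoxymethoxy)phenol
Product: 20 1-{3-[(2R,3R)-4-[(tert-butyldimethylsilyl)oxy]-3-methyl-2-(3-methylbut-2-en-1-yl)butyl]-2-hydroxy-4,6-bis(methoxymethoxy)phenyl}ethan-1-one, via bromomagnesium phenoxide 19 (not isolated)
Conditions: EtMgBr (1.05 equiv), Et2O, 0 °C; solvent switch to toluene; AcCl (1.1 equiv), rt to 60 °C; aq NH4Cl
Reagents that add atoms: acetyl chloride, CC(=O)Cl; ethylmagnesium bromide, CC[Mg]Br (MgBr of 19 only)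
Why: Magnesium-phenoxide-templated ortho-acylation (Friedel–Crafts type, Sartori–Casiraghi): the acyl chloride is delivered through the O–Mg chelate to the only free ortho carbon, not to the position between the two MOM ethers.

Step 11
Reactants: 1 resorcinol
Product: 22 2,4-dihydroxybenzaldehyde, via iminium chloride 21 (not isolated)
Conditions: POCl3 (1.2 equiv), DMF (1.5 equiv), MeCN, −15 °C to rt; then H2O, 50 °C
Reagents that add atoms: N,N-dimethylformamide, CN(C)C=O; water, O; phosphoryl chloride, O=P(Cl)(Cl)Cl (chloride of 21 only)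
Why: Vilsmeier–Haack formylation at C4 of resorcinol (para to one OH, ortho to the other), then hydrolysis of the iminium salt.

Step 12
Reactants: 22 2,4-dihydroxybenzaldehyde
Product: 24 2-methoxy-4-(methoxymethoxy)benzaldehyde, via 2-hydroxy-4-(methoxymethoxy)benzaldehyde 23 (not isolated)
Conditions: MOMCl (1.05 equiv), K2CO3 (3 equiv), acetone, 0 °C to rt; then MeI (3 equiv), reflux
Reagents that add atoms: chloromethyl methyl ether, COCCl; iodomethane, CI
Why: Sequential one-pot Williamson etherification: the non-chelated 4-OH reacts first because the 2-OH is held in a hydrogen bond to the aldehyde, and the 2-OH is methylated on heating.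

Step 13
Reactants: 20 1-{3-[(2R,3R)-4-[(tert-butyldimethylsilyl)oxy]-3-methyl-2-(3-methylbut-2-en-1-yl)butyl]-2-hydroxy-4,6-bis(methoxymethoxy)phenyl}ethan-1-one; 24 2-methoxy-4-(methoxymethoxy)benzaldehyde
Product: 25 (E)-1-{3-[(2R,3R)-4-[(tert-butyldimethylsilyl)oxy]-3-methyl-2-(3-methylbut-2-en-1-yl)butyl]-2-hydroxy-4,6-bis(methoxymethoxy)phenyl}-3-[2-methoxy-4-(methoxymethoxy)phenyl]prop-2-en-1-one
Conditions: KOH (50% aq, 10 equiv), EtOH, 0 °C to rt, 24–36 h
Reagents that add atoms: none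
Why: Claisen–Schmidt aldol condensation with E1cB dehydration to the E-enone; the existing stereocentres are remote and non-acidic.

Step 14
Reactants: 25 (E)-1-{3-[(2R,3R)-4-[(tert-butyldimethylsilyl)oxy]-3-methyl-2-(3-methylbut-2-en-1-yl)butyl]-2-hydroxy-4,6-bis(methoxymethoxy)phenyl}-3-[2-methoxy-4-(methoxymethoxy)phenyl]prop-2-en-1-one
Product: 26 (2S)-8-[(2R,3R)-4-[(tert-butyldimethylsilyl)oxy]-3-methyl-2-(3-methylbut-2-en-1-yl)butyl]-2-[2-methoxy-4-(methoxymethoxy)phenyl]-5,7-bis(methoxymethoxy)-2,3-dihydro-4H-chromen-4-one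
Conditions: quinidine- or quinine-derived bifunctional thiourea [N-(3,5-bis(trifluoromethyl)phenyl)-N'-(9-deoxy-epi-quinidin-9-yl or -quinin-9-yl)thiourea] (15 mol %, using the pseudo-enantiomer that gives the (2S)-flavanone), toluene, 25–40 °C, 48–72 h
Reagents that add atoms: none
Why: Organocatalytic intramolecular oxa-Michael addition (biomimetic chalcone–flavanone cyclisation): the quinuclidine activates the phenol and the thiourea binds the enone so that one enone face is attacked, setting C2 (S) under catalyst control, and only the 2'-OH is free so only the 8-substituted chromanone can form.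

Step 15
Reactants: 26 (2S)-8-[(2R,3R)-4-[(tert-butyldimethylsilyl)oxy]-3-methyl-2-(3-methylbut-2-en-1-yl)butyl]-2-[2-methoxy-4-(methoxymethoxy)phenyl]-5,7-bis(methoxymethoxy)-2,3-dihydro-4H-chromen-4-one
Product: 27 (2S)-5,7-dihydroxy-2-(4-hydroxy-2-methoxyphenyl)-8-[(2R,3R)-4-hydroxy-3-methyl-2-(3-methylbut-2-en-1-yl)butyl]-2,3-dihydro-4H-chromen-4-one
Conditions: 3 M HCl (aq), MeOH, 50 °C, 2–4 h
Reagents that add atoms: none
Why: Acid-catalysed acetal exchange and desilylation remove the three MOM ethers and the TBS ether in one operation; C2 is configurationally stable in acid and the aryl methyl ether is not touched.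

**Compound list**
1 | resorcinol | Oc1cccc(O)c1 | starting material
2 | 1,3-bis(methoxymethoxy)benzene | COCOc1cccc(OCOC)c1 | intermediate
3 | 2-[3,5-bis(methoxymethoxy)phenyl]-4,4,5,5-tetramethyl-1,3,2-dioxaborolane | COCOc1cc(OCOC)cc(c1)B1OC(C)(C)C(C)(C)O1 | intermediate
4 | 3,5-bis(methoxymethoxy)phenol | COCOc1cc(O)cc(OCOC)c1 | intermediate
5 | 2-hydroxy-4,6-bis(methoxymethoxy)benzaldehyde | COCOc1cc(O)c(C=O)c(OCOC)c1 | intermediate
6 | (S)-3-bromo-2-methylpropan-1-ol | BrC[C@@H](C)CO | starting material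
7 | (S)-(3-bromo-2-methylpropoxy)(tert-butyl)dimethylsilane | BrC[C@@H](C)CO[Si](C)(C)C(C)(C)C | intermediate
8 | (R)-3-[(tert-butyldimethylsilyl)oxy]-2-methylpropyl 2,4,6-triisopropylbenzoate | CC(C)c1cc(C(C)C)c(C(=O)OC[C@@H](C)CO[Si](C)(C)C(C)(C)C)c(C(C)C)c1 | intermediate
9 | 1-chloro-3-methylbut-2-ene | CC(C)=CCCl | starting material
10 | 4,4,5,5-tetramethyl-2-(3-methylbut-2-en-1-yl)-1,3,2-dioxaborolane | CC(C)=CCB1OC(C)(C)C(C)(C)O1 | intermediate
11 | [(1S,2S)-3-[(tert-butyldimethylsilyl)oxy]-2-methyl-1-(2,4,6-triisopropylbenzoyloxy)propyl]lithium (sparteine complex, ligand not drawn) | [Li][C@H](OC(=O)c1c(C(C)C)cc(C(C)C)cc1C(C)C)[C@@H](C)CO[Si](C)(C)C(C)(C)C | intermediate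
12 | lithium [(1S,2S)-3-[(tert-butyldimethylsilyl)oxy]-2-methyl-1-(2,4,6-triisopropylbenzoyloxy)propyl](3-methylbut-2-en-1-yl)(pinacolato)borate | [Li+].CC(C)=CC[B-]1(OC(C)(C)C(C)(C)O1)[C@H](OC(=O)c1c(C(C)C)cc(C(C)C)cc1C(C)C)[C@@H](C)CO[Si](C)(C)C(C)(C)C | intermediate
13 | tert-butyl{[(2R,3S)-2,6-dimethyl-3-(4,4,5,5-tetramethyl-1,3,2-dioxaborolan-2-yl)hept-5-en-1-yl]oxy}dimethylsilane | CC1(C)OB(OC1(C)C)[C@@H](CC=C(C)C)[C@@H](C)CO[Si](C)(C)C(C)(C)C | intermediate
14 | [(2R,3S)-1-[(tert-butyldimethylsilyl)oxy]-2,6-dimethylhept-5-en-3-yl]boronic acid | OB(O)[C@@H](CC=C(C)C)[C@@H](C)CO[Si](C)(C)C(C)(C)C | intermediate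
15 | N'-[(E)-[2-hydroxy-4,6-bis(methoxymethoxy)phenyl]methylidene]-4-methylbenzenesulfonohydrazide | COCOc1cc(O)c(/C=N/NS(=O)(=O)c2ccc(C)cc2)c(OCOC)c1 | intermediate
16 | 2-(diazomethyl)-3,5-bis(methoxymethoxy)phenol | COCOc1cc(O)c(C=[N+]=[N-])c(OCOC)c1 | intermediate
17 | [(2R,3R)-4-[(tert-butyldimethylsilyl)oxy]-1-[2-hydroxy-4,6-bis(methoxymethoxy)phenyl]-3-methyl-2-(3-methylbut-2-en-1-yl)butyl]boronic acid (both C1 epimers) | COCOc1cc(O)c(C(B(O)O)[C@@H](CC=C(C)C)[C@@H](C)CO[Si](C)(C)C(C)(C)C)c(OCOC)c1 | intermediate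
18 | 2-[(2R,3R)-4-[(tert-butyldimethylsilyl)oxy]-3-methyl-2-(3-methylbut-2-en-1-yl)butyl]-3,5-bis(methoxymethoxy)phenol | COCOc1cc(O)c(C[C@@H](CC=C(C)C)[C@@H](C)CO[Si](C)(C)C(C)(C)C)c(OCOC)c1 | intermediate
19 | bromomagnesium 2-[(2R,3R)-4-[(tert-butyldimethylsilyl)oxy]-3-methyl-2-(3-methylbut-2-en-1-yl)butyl]-3,5-bis(methoxymethoxy)phenoxide | COCOc1cc(O[Mg]Br)c(C[C@@H](CC=C(C)C)[C@@H](C)CO[Si](C)(C)C(C)(C)C)c(OCOC)c1 | intermediate
20 | 1-{3-[(2R,3R)-4-[(tert-butyldimethylsilyl)oxy]-3-methyl-2-(3-methylbut-2-en-1-yl)butyl]-2-hydroxy-4,6-bis(methoxymethoxy)phenyl}ethan-1-one | CC(=O)c1c(O)c(C[C@@H](CC=C(C)C)[C@@H](C)CO[Si](C)(C)C(C)(C)C)c(OCOC)cc1OCOC | intermediate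
21 | [(2,4-dihydroxyphenyl)methylidene]dimethylazanium chloride | C[N+](C)=Cc1ccc(O)cc1O.[Cl-] | intermediate
22 | 2,4-dihydroxybenzaldehyde | O=Cc1ccc(O)cc1O | intermediate
23 | 2-hydroxy-4-(methoxymethoxy)benzaldehyde | COCOc1ccc(C=O)c(O)c1 | intermediate
24 | 2-methoxy-4-(methoxymethoxy)benzaldehyde | COCOc1ccc(C=O)c(OC)c1 | intermediate
25 | (E)-1-{3-[(2R,3R)-4-[(tert-butyldimethylsilyl)oxy]-3-methyl-2-(3-methylbut-2-en-1-yl)butyl]-2-hydroxy-4,6-bis(methoxymethoxy)phenyl}-3-[2-methoxy-4-(methoxymethoxy)phenyl]prop-2-en-1-one | COCOc1ccc(/C=C/C(=O)c2c(O)c(C[C@@H](CC=C(C)C)[C@@H](C)CO[Si](C)(C)C(C)(C)C)c(OCOC)cc2OCOC)c(OC)c1 | intermediate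
26 | (2S)-8-[(2R,3R)-4-[(tert-butyldimethylsilyl)oxy]-3-methyl-2-(3-methylbut-2-en-1-yl)butyl]-2-[2-methoxy-4-(methoxymethoxy)phenyl]-5,7-bis(methoxymethoxy)-2,3-dihydro-4H-chromen-4-one | COc1cc(OCOC)ccc1[C@@H]1CC(=O)c2c(OCOC)cc(OCOC)c(C[C@@H](CC=C(C)C)[C@@H](C)CO[Si](C)(C)C(C)(C)C)c2O1 | intermediate
27 | (2S)-5,7-dihydroxy-2-(4-hydroxy-2-methoxyphenyl)-8-[(2R,3R)-4-hydroxy-3-methyl-2-(3-methylbut-2-en-1-yl)butyl]-2,3-dihydro-4H-chromen-4-one (CNP0081318.1) | COc1cc(O)ccc1[C@@H]1CC(=O)c2c(O)cc(O)c(C[C@@H](CC=C(C)C)[C@@H](C)CO)c2O1 | target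

**Step count**
Total: 15 steps. Longest linear sequence: 9 steps (6 → 7 → 8 → 13 → 14 → 18 → 20 → 25 → 26 → 27; steps 4, 5, 7, 8, 9, 10, 13, 14, 15).

**Steps most likely to fail**

Step 9 (the proposed new coupling). The α-branched boronic acid may capture the diazoalkane too slowly, so that azine or carbene products win, or the benzylic boronic acid 17 may resist protodeboronation. The fallback is the known lithiation–borylation of a benzylic carbamate followed by protodeboronation. It sets out from aldehyde 5 and pinacol boronate 13 (step 8 is then skipped) and returns to the route at phenol 18. Aldehyde 5 is silylated (TIPSOTf, 2,6-lutidine, CH2Cl2) to 2,4-bis(methoxymethoxy)-6-[(triisopropylsilyl)oxy]benzaldehyde F1, reduced (NaBH4, MeOH, 0 °C) to [2,4-bis(methoxymethoxy)-6-[(triisopropylsilyl)oxy]phenyl]methanol F2, and carbamoylated (iPr2NCOCl, NaH, THF) to [2,4-bis(methoxymethoxy)-6-[(triisopropylsilyl)oxy]phenyl]methyl N,N-diisopropylcarbamate F3. F3 is lithiated (s-BuLi, TMEDA, Et2O, −78 °C), treated with 13 and warmed, so that the C2'' group migrates from boron to the benzylic carbon with retention and gives the secondary benzylic pinacol boronate F4. CsF and H2O in dioxane at 60 °C then protodeboronate it and cleave the aryl silyl ether, leaving the alkyl TBS ether, to give 18.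

Step 10 (ortho-acetylation through the magnesium phenoxide). O-acylation or MOM loss caused by the magnesium halide could compete. The fallback replaces direct acylation by formylation, methyl addition and oxidation; it sets out from 18 and returns at 20. Magnesium-mediated ortho-formylation (MgCl2, Et3N, (CH2O)n, MeCN, reflux) gives 3-[(2R,3R)-4-[(tert-butyldimethylsilyl)oxy]-3-methyl-2-(3-methylbut-2-en-1-yl)butyl]-2-hydroxy-4,6-bis(methoxymethoxy)benzaldehyde F5. MeMgBr (3 equiv, THF, 0 °C) gives 2-[(2R,3R)-4-[(tert-butyldimethylsilyl)oxy]-3-methyl-2-(3-methylbut-2-en-1-yl)butyl]-6-(1-hydroxyethyl)-3,5-bis(methoxymethoxy)phenol F6 as a carbinol mixture, and MnO2 in CH2Cl2 oxidises it to 20.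

Step 14 (catalytic asymmetric oxa-Michael). The cyclisation is reversible, selectivity on unactivated 2'-hydroxychalcones can be moderate, and the sense of induction has to be confirmed (CD). The fallback gives up catalyst control in the ring closure and uses a kinetic resolution; it sets out from 25 and returns at 26. NaOAc in refluxing EtOH closes the ring without selectivity at C2 and gives 26 together with its C2 epimer, (2R)-8-[(2R,3R)-4-[(tert-butyldimethylsilyl)oxy]-3-methyl-2-(3-methylbut-2-en-1-yl)butyl]-2-[2-methoxy-4-(methoxymethoxy)phenyl]-5,7-bis(methoxymethoxy)-2,3-dihydro-4H-chromen-4-one F7. Noyori transfer hydrogenation (RuCl[(R,R)-TsDPEN](p-cymene), HCO2H/Et3N, rt) then reduces only the 2R epimer to the cis alcohol (2R,4R)-8-[(2R,3R)-4-[(tert-butyldimethylsilyl)oxy]-3-methyl-2-(3-methylbut-2-en-1-yl)butyl]-2-[2-methoxy-4-(methoxymethoxy)phenyl]-5,7-bis(methoxymethoxy)-3,4-dihydro-2H-chromen-4-ol F8. Ketone 26 is left behind and separated by chromatography.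

Further compounds
F1 | step 9 | 2,4-bis(methoxymethoxy)-6-[(triisopropylsilyl)oxy]benzaldehyde | COCOc1cc(O[Si](C(C)C)(C(C)C)C(C)C)c(C=O)c(OCOC)c1
F2 | step 9 | [2,4-bis(methoxymethoxy)-6-[(triisopropylsilyl)oxy]phenyl]methanol | COCOc1cc(O[Si](C(C)C)(C(C)C)C(C)C)c(CO)c(OCOC)c1
F3 | step 9 | [2,4-bis(methoxymethoxy)-6-[(triisopropylsilyl)oxy]phenyl]methyl N,N-diisopropylcarbamate | COCOc1cc(O[Si](C(C)C)(C(C)C)C(C)C)c(COC(=O)N(C(C)C)C(C)C)c(OCOC)c1
F4 | step 9 | tert-butyl{[(2R,3R)-4-[2,4-bis(methoxymethoxy)-6-[(triisopropylsilyl)oxy]phenyl]-2-methyl-3-(3-methylbut-2-en-1-yl)-4-(4,4,5,5-tetramethyl-1,3,2-dioxaborolan-2-yl)butyl]oxy}dimethylsilane (both C4 epimers) | COCOc1cc(O[Si](C(C)C)(C(C)C)C(C)C)c(C(B2OC(C)(C)C(C)(C)O2)[C@@H](CC=C(C)C)[C@@H](C)CO[Si](C)(C)C(C)(C)C)c(OCOC)c1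
F5 | step 10 | 3-[(2R,3R)-4-[(tert-butyldimethylsilyl)oxy]-3-methyl-2-(3-methylbut-2-en-1-yl)butyl]-2-hydroxy-4,6-bis(methoxymethoxy)benzaldehyde | O=Cc1c(O)c(C[C@@H](CC=C(C)C)[C@@H](C)CO[Si](C)(C)C(C)(C)C)c(OCOC)cc1OCOC
F6 | step 10 | 2-[(2R,3R)-4-[(tert-butyldimethylsilyl)oxy]-3-methyl-2-(3-methylbut-2-en-1-yl)butyl]-6-(1-hydroxyethyl)-3,5-bis(methoxymethoxy)phenol (both carbinol epimers) | CC(O)c1c(O)c(C[C@@H](CC=C(C)C)[C@@H](C)CO[Si](C)(C)C(C)(C)C)c(OCOC)cc1OCOC
F7 | step 14 | (2R)-8-[(2R,3R)-4-[(tert-butyldimethylsilyl)oxy]-3-methyl-2-(3-methylbut-2-en-1-yl)butyl]-2-[2-methoxy-4-(methoxymethoxy)phenyl]-5,7-bis(methoxymethoxy)-2,3-dihydro-4H-chromen-4-one | COc1cc(OCOC)ccc1[C@H]1CC(=O)c2c(OCOC)cc(OCOC)c(C[C@@H](CC=C(C)C)[C@@H](C)CO[Si](C)(C)C(C)(C)C)c2O1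
F8 | step 14 | (2R,4R)-8-[(2R,3R)-4-[(tert-butyldimethylsilyl)oxy]-3-methyl-2-(3-methylbut-2-en-1-yl)butyl]-2-[2-methoxy-4-(methoxymethoxy)phenyl]-5,7-bis(methoxymethoxy)-3,4-dihydro-2H-chromen-4-ol | COc1cc(OCOC)ccc1[C@H]1C[C@@H](O)c2c(OCOC)cc(OCOC)c(C[C@@H](CC=C(C)C)[C@@H](C)CO[Si](C)(C)C(C)(C)C)c2O1
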